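The runs are calculated from invented constants.

Watch the target, and count it per enzyme. The dusk flask, which is the flask asked about, and the colder dawn flask carry the same charge.

| flask | starting material | second substrate | free enzyme | added ligand | temperature | remark | time |
|---|---|---|---|---|---|---|---|
| dusk | 20 mM | 20 mM | 2 µM | 1.7 µM | 30 °C | the very flask that is asked about, followed so far |  |
| dawn | 20 mM | 20 mM | 2 µM | 1.7 µM | 25 °C | run made earlier |  |
| flask | 20 mM | 20.0 mM | 2.0 µM | 1.7 µM | 30 °C |  | 15 h |

| run | time / min | target / % |
|---|---|---|
| dusk | 80.0 | 10.6 |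
| dusk | 240 | 20.8 |
| dusk | 480 | 26.0 |
| dusk | 600 | 27.1 |
| dusk | 900 | 28.4 |
| dawn | 80.0 | 6.1 |
| dawn | 240 | 12.7 |
| dawn | 480 | 18.9 |
| dawn | 600 | 20.0 |
| dawn | 900 | 23.0 |

(standard deviation of a reading: 0.3 percentage points)

- removed target is counted in
- additions bring no volume worth counting

- violet: change nothing and wait 8.0 h more
- ochre: at 15 h add free enzyme, 50.0% of the amount charged, then wait 8.0 h
- blue: at 15 h raise the temperature by 10 K, then wait 8.0 h
- green: at 15 h take out 90% of the target then present, then wait 8.0 h

* target, in percent of the starting material first charged, at 15 h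
* the remedy with the largest gain of target, or "none" below 2 percentage points (violet / ochre / blue / green / none)
* target present, with what was taken out counted in, in percent of the starting material first charged, after violet
* target present, with what was taken out counted in, in percent of the starting material first charged, after green

Take the dusk flask in slow motion, counting target made per free enzyme charged, per minute. In the first instants, up to 80.0 min, it runs at 13.2 min⁻¹. In the middle, from 240 min to 480 min, it runs at 2.17 min⁻¹. At the end, from 600 min to 900 min, it crawls at 0.433 min⁻¹, a fall by a factor of 30.5. Yet 71.6% of the starting material is unconverted, and even a rate following the square of that share gives a factor of 1.95, far smaller than the fall. Expect a catalyst that stops. Check the dawn flask for the sign: over that last stretch it gains 3 percentage points where the dusk flask gains 1.3 points, with a scatter of 0.3 points on each reading.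

So carry one number, 2840 for the dusk flask: c(target) at the last reading over c(free enzyme) charged, the total turnover number. My reckoning for this flask runs as follows. Read 28.4% at 15 h. Violet, with the last rate held flat for 8.0 h, gives 2.1 points, and that rate is still falling, so expect its gain below the 2 points margin. Ochre brings 1.00 µM of fresh free enzyme, and the count gives 14 points.

The forecast gives 28.3% (27.9% to 28.8%), 28.7% after violet (28.2% to 29.6%), 28.8% after green (28.2% to 30.5%), and ochre as best, on the ground that “the plateau is dead enzyme, not equilibrium”.

The flask gives 28.3% at 15 h, 28.6% after violet and 28.6% after green. The best remedy is ochre, with a gain of 12 points, where the count said 14 points; violet gains 0.28 points, blue 0.48 points, green 0.28 points. At 900 min the flask holds 1.15% of its catalyst in a form that can turn over, with 72% of the starting material left.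

    free enzyme → unfolded enzyme (k = 2.74 × 10⁻⁶ s⁻¹, Ea = 182 kJ mol⁻¹)
    starting material + free enzyme ⇌ complex A (K = 65.0 M⁻¹, k = 32100 M⁻¹ s⁻¹, Ea = 24.0 kJ mol⁻¹, ΔH = −5.00 kJ mol⁻¹)
    complex A → free enzyme + target (k = 0.806 s⁻¹, Ea = 69.0 kJ mol⁻¹)
    second substrate + free enzyme ⇌ complex B (K = 58.8 M⁻¹, k = 17900 M⁻¹ s⁻¹, Ea = 8.00 kJ mol⁻¹, ΔH = −82.0 kJ mol⁻¹)
    complex B → free enzyme + second product (k = 0.610 s⁻¹, Ea = 69.0 kJ mol⁻¹)
    free enzyme + added ligand ⇌ idle complex, settled at all times (K = 3.20 × 10⁵ M⁻¹, ΔH = −47.0 kJ mol⁻¹)
    complex B → spent catalyst (k = 2.93 × 10⁻⁴ s⁻¹, Ea = 105 kJ mol⁻¹)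
    (constants at 30 °C)

Now carry the count to the neighbour flask, charged with 0.0034 mM of free enzyme. There 2840 turnovers per enzyme give 48.3% of target. The neighbour flask gives 46.2% at 15 h.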